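## Retrosynthetic overview

1. Target 13 ⇐ 12 by selective cleavage of the two anisyl methyl ethers and the benzyl ether; 12 ⇐ aryl ester 11 by photo-Fries rearrangement, which forms the aryl–C(=O) bond next to the stereocentre with light.
2. 11 ⇐ triflate 9 + enaminone 8: one SN2 (inversion) forms the C3–Cα bond and closes the pyranone ring, the only ring built in the route.
3. Hydroxy ester 6 ⇐ acid 4 + 3-methoxyphenol; 4 ⇐ glycidate 1 + anisole by Friedel–Crafts opening at C3, which gives the Ar2CH unit.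
4. The single stereocentre is C2 of bought 1: kept in steps 1–2, inverted once in step 4, kept in steps 5–6.

Assumption: the centre written [C@@H] in the target is (R); 1 (the bulk diltiazem intermediate) and 7 are catalogue compounds.

## Route

Step 1
Reactants: 1 methyl (2R,3S)-3-(4-methoxyphenyl)oxirane-2-carboxylate; 2 anisole
Product: 4 (2R)-2-hydroxy-3,3-bis(4-methoxyphenyl)propanoic acid, via methyl ester 3 (not isolated)
Conditions: 2 (8 equiv), BF3·OEt2 (20 mol %), CH2Cl2, −40 → 0 °C; then LiOH, THF/H2O, rt; aq. HCl; crystallise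
Reagents that add atoms: lithium hydroxide, [Li+].[OH-]
Why: Friedel–Crafts alkylation by a Lewis-acid-opened epoxide: the epoxide opens at the p-anisyl-stabilised benzylic C3, anisole attacks para so C3 becomes a non-stereogenic Ar2CH carbon, the C2–O bond is never broken so the bought (2R) centre is carried over, and the carbinol centre is not base-labile during the one-pot saponification.

Step 2
Reactants: 4 (2R)-2-hydroxy-3,3-bis(4-methoxyphenyl)propanoic acid; 5 3-methoxyphenol
Product: 6 3-methoxyphenyl (2R)-2-hydroxy-3,3-bis(4-methoxyphenyl)propanoate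
Conditions: 5 (3 equiv), EDC·HCl, DMAP (10 mol %), CH2Cl2, 0 °C → rt
Reagents that add atoms: none
Why: Steglich-type carbodiimide esterification in which the excess phenol out-competes the hindered secondary OH next to the Ar2CH group, and an α-hydroxy acid has no oxazolone pathway, so C2 stays (R).

Step 3
Reactants: 7 1-[4-(benzyloxy)-2-hydroxyphenyl]ethan-1-one
Product: 8 (2E)-1-[4-(benzyloxy)-2-hydroxyphenyl]-3-(dimethylamino)prop-2-en-1-one
Conditions: DMF-DMA (1.5 equiv), toluene, 90 °C
Reagents that add atoms: N,N-dimethylformamide dimethyl acetal, COC(OC)N(C)C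
Why: Formamide-acetal condensation of the acetyl CH3 gives the E-enaminone, a standard chromone precursor; the chelated 2-OH and the benzyl ether are inert and no stereocentre is involved.

Step 4
Reactants: 6 3-methoxyphenyl (2R)-2-hydroxy-3,3-bis(4-methoxyphenyl)propanoate; 8 (2E)-1-[4-(benzyloxy)-2-hydroxyphenyl]-3-(dimethylamino)prop-2-en-1-one
Product: 11 3-methoxyphenyl (2R)-2-[7-(benzyloxy)-4-oxo-4H-chromen-3-yl]-3,3-bis(4-methoxyphenyl)propanoate, via triflate 9 (not isolated), via C-alkylated enaminone 10 (not isolated)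
Conditions: Tf2O (1.05 equiv), 2,6-lutidine (1.1 equiv), CH2Cl2, −78 °C; then 8 (2 equiv), −40 → 25 °C
Reagents that add atoms: trifluoromethanesulfonic anhydride, O=S(=O)(OS(=O)(=O)C(F)(F)F)C(F)(F)F (its CF3SO2 group sits only in 9 and leaves again before 11)
Why: Proposed new method: stereoinvertive SN2 C-alkylation/annulation of an o-hydroxyaryl enaminone with a non-racemic secondary α-triflyloxy ester — the enaminone carbonyl oxygen is tied up in a hydrogen bond to the phenol, so the soft α-carbon (Stork-type enamine reactivity) displaces the α-carbonyl triflate from the back side, which is the only bond-forming event at the stereocentre (clean inversion; the descriptor stays R only because the new carbon substituent ranks below CO2Ar), the iminium loses a proton to give 10, and its phenol then adds to the β-carbon and expels Me2NH (trapped as its triflate salt, so the aryl ester is not aminolysed) to close the pyranone; the closest known reactions are the electrophile-triggered α-C–H functionalisation/chromone annulation of o-hydroxyaryl enaminones and the inversion alkylation of stabilised enolates by 2-triflyloxy esters.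

Step 5
Reactants: 11 3-methoxyphenyl (2R)-2-[7-(benzyloxy)-4-oxo-4H-chromen-3-yl]-3,3-bis(4-methoxyphenyl)propanoate
Product: 12 7-(benzyloxy)-3-[(2R)-1-(2-hydroxy-4-methoxyphenyl)-3,3-bis(4-methoxyphenyl)-1-oxopropan-2-yl]-4H-chromen-4-one
Conditions: hν (275 nm UV-C LED, quartz flow cell), degassed MeCN (3 mM), 15 °C
Reagents that add atoms: none
Why: Photo-Fries rearrangement: excitation of the aryl ester cleaves the O–C(=O) bond and the caged acyl/phenoxyl pair recombines at the ortho carbon para to OMe, giving the free 2-hydroxy-4-methoxyphenyl ketone under neutral conditions; the α-carbon is not a radical centre in the pair, so its (R) configuration is retained.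

Step 6
Reactants: 12 7-(benzyloxy)-3-[(2R)-1-(2-hydroxy-4-methoxyphenyl)-3,3-bis(4-methoxyphenyl)-1-oxopropan-2-yl]-4H-chromen-4-one
Product: 13 7-hydroxy-3-[(2R)-1-(2-hydroxy-4-methoxyphenyl)-3,3-bis(4-hydroxyphenyl)-1-oxopropan-2-yl]-4H-chromen-4-one
Conditions: BBr3 (7 equiv), CH2Cl2, −78 → 0 °C; then H2O, 0 °C
Reagents that add atoms: none
Why: Lewis-acid ether cleavage with BBr3 removes the benzyl ether and the two electron-rich anisyl methyl ethers, while the OMe para to the ketone is a vinylogous ester oxygen, further deactivated once the ortho-OH/C=O pair is boron-chelated, and should survive at ≤ 0 °C; no base is present and the hindered α-CH is not expected to enolise at this temperature.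

## Compound list

1 | methyl (2R,3S)-3-(4-methoxyphenyl)oxirane-2-carboxylate | COC(=O)[C@@H]1O[C@H]1c1ccc(OC)cc1 | starting material
2 | anisole (methoxybenzene) | COc1ccccc1 | starting material
3 | methyl (2R)-2-hydroxy-3,3-bis(4-methoxyphenyl)propanoate | COC(=O)[C@H](O)C(c1ccc(OC)cc1)c1ccc(OC)cc1 | intermediate
4 | (2R)-2-hydroxy-3,3-bis(4-methoxyphenyl)propanoic acid | OC(=O)[C@H](O)C(c1ccc(OC)cc1)c1ccc(OC)cc1 | intermediate
5 | 3-methoxyphenol | COc1cccc(O)c1 | starting material
6 | 3-methoxyphenyl (2R)-2-hydroxy-3,3-bis(4-methoxyphenyl)propanoate | COc1cccc(OC(=O)[C@H](O)C(c2ccc(OC)cc2)c2ccc(OC)cc2)c1 | intermediate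
7 | 1-[4-(benzyloxy)-2-hydroxyphenyl]ethan-1-one | CC(=O)c1ccc(OCc2ccccc2)cc1O | starting material
8 | (2E)-1-[4-(benzyloxy)-2-hydroxyphenyl]-3-(dimethylamino)prop-2-en-1-one | CN(C)/C=C/C(=O)c1ccc(OCc2ccccc2)cc1O | intermediate
9 | 3-methoxyphenyl (2R)-3,3-bis(4-methoxyphenyl)-2-[(trifluoromethanesulfonyl)oxy]propanoate | COc1cccc(OC(=O)[C@H](OS(=O)(=O)C(F)(F)F)C(c2ccc(OC)cc2)c2ccc(OC)cc2)c1 | intermediate
10 | 3-methoxyphenyl (2R)-3-[4-(benzyloxy)-2-hydroxybenzoyl]-2-[bis(4-methoxyphenyl)methyl]-4-(dimethylamino)but-3-enoate (enamine E/Z not defined) | COc1cccc(OC(=O)[C@@H](C(=CN(C)C)C(=O)c2ccc(OCc3ccccc3)cc2O)C(c2ccc(OC)cc2)c2ccc(OC)cc2)c1 | intermediate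
11 | 3-methoxyphenyl (2R)-2-[7-(benzyloxy)-4-oxo-4H-chromen-3-yl]-3,3-bis(4-methoxyphenyl)propanoate | COc1cccc(OC(=O)[C@@H](c2coc3cc(OCc4ccccc4)ccc3c2=O)C(c2ccc(OC)cc2)c2ccc(OC)cc2)c1 | intermediate
12 | 7-(benzyloxy)-3-[(2R)-1-(2-hydroxy-4-methoxyphenyl)-3,3-bis(4-methoxyphenyl)-1-oxopropan-2-yl]-4H-chromen-4-one | COc1ccc(C(=O)[C@@H](c2coc3cc(OCc4ccccc4)ccc3c2=O)C(c2ccc(OC)cc2)c2ccc(OC)cc2)c(O)c1 | intermediate
13 | 7-hydroxy-3-[(2R)-1-(2-hydroxy-4-methoxyphenyl)-3,3-bis(4-hydroxyphenyl)-1-oxopropan-2-yl]-4H-chromen-4-one | COc1ccc(C(=O)[C@@H](c2coc3cc(O)ccc3c2=O)C(c2ccc(O)cc2)c2ccc(O)cc2)c(O)c1 | target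

## Step count and risks

Total steps: 6 (steps 1, 2, 4, 5, 6 in line; step 3 makes the enaminone partner). Longest linear sequence: 5 steps from 1.

**Risk 1 — step 4 (the proposed new step).** The enaminone 8 is only a moderate carbon nucleophile toward a hindered secondary triflate. O-alkylation (with later O→C transfer eroding ee), anisyl-assisted ionisation of 9 (1,2-aryl shift) or elimination to the 3,3-diarylacrylate can compete.

Fallback with known chemistry (inversion alkylation of a β-keto ester enolate by a 2-triflyloxy ester, decarboxylation, formylative chromone closure). It sets out from 6 (through the same triflate 9) with a nucleophile built from 7, and comes back at 11. Ketone 7 is protected (NaH, MOMCl, DMF) as 1-[4-(benzyloxy)-2-(methoxymethoxy)phenyl]ethan-1-one F1. F1 is C-acylated (NaH, diallyl carbonate, THF, reflux) to prop-2-en-1-yl 3-[4-(benzyloxy)-2-(methoxymethoxy)phenyl]-3-oxopropanoate F2. Its sodium enolate displaces the triflate of 9 (THF, −40 → 0 °C, inversion) to give 4-(3-methoxyphenyl) 1-(prop-2-en-1-yl) (3R)-2-[4-(benzyloxy)-2-(methoxymethoxy)benzoyl]-3-[bis(4-methoxyphenyl)methyl]butanedioate F3 as a C2-epimer mixture. Pd(PPh3)4 with HCO2H/Et3N removes the allyl ester with decarboxylation to give 3-methoxyphenyl (2S)-4-[4-(benzyloxy)-2-(methoxymethoxy)phenyl]-2-[bis(4-methoxyphenyl)methyl]-4-oxobutanoate F4 (same spatial arrangement; the descriptor changes by CIP ranking only). DMF/BF3·OEt2/MsCl at 60 °C then cleaves the MOM ether, formylates the CH2 and closes the pyranone to 11.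

**Risk 2 — step 5.** The chromone absorbs most of the light (inner filter, low quantum efficiency). The other ortho and the para Fries isomers, decarbonylation of the acyl radical, and photolysis of the benzyl ether can lower the yield.

Fallback (thermal acyl–aryl bond formation). It sets out from 11 and comes back at 13. Ester 11 is converted with Me2AlSPh (AlMe3/PhSH, CH2Cl2, 0 °C) into S-phenyl (2R)-2-[7-(benzyloxy)-4-oxo-4H-chromen-3-yl]-3,3-bis(4-methoxyphenyl)propanethioate F5. A neutral Liebeskind–Srogl coupling with (2,4-dimethoxyphenyl)boronic acid (Pd2(dba)3, tri(2-furyl)phosphine, CuTC, THF, 50 °C) gives 7-(benzyloxy)-3-[(2R)-1-(2,4-dimethoxyphenyl)-3,3-bis(4-methoxyphenyl)-1-oxopropan-2-yl]-4H-chromen-4-one F6. BBr3 under the step 6 conditions, where the ortho OMe is lost first by chelation, then gives 13.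

**Risk 3 — step 6.** The para-OMe of the benzoyl ring may be partly cleaved (over-demethylation), and prolonged Lewis-acid exposure could enolise the α-CH.

Fallback (all ethers are removed before the methoxy-bearing ring is attached, so nothing has to be spared). It sets out from 11 and comes back at 13. Ester 11 is saponified briefly (LiOH, THF/H2O, 0 °C) to (2R)-2-[7-(benzyloxy)-4-oxo-4H-chromen-3-yl]-3,3-bis(4-methoxyphenyl)propanoic acid F7. Exhaustive BBr3 (CH2Cl2, 0 °C → rt) gives (2R)-2-(7-hydroxy-4-oxo-4H-chromen-3-yl)-3,3-bis(4-hydroxyphenyl)propanoic acid F8. DIC with a large excess of 5 gives 3-methoxyphenyl (2R)-2-(7-hydroxy-4-oxo-4H-chromen-3-yl)-3,3-bis(4-hydroxyphenyl)propanoate F9. Irradiation as in step 5 then gives 13 directly.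

## Further compounds

F1 | step 4 | 1-[4-(benzyloxy)-2-(methoxymethoxy)phenyl]ethan-1-one | CC(=O)c1ccc(OCc2ccccc2)cc1OCOC
F2 | step 4 | prop-2-en-1-yl 3-[4-(benzyloxy)-2-(methoxymethoxy)phenyl]-3-oxopropanoate | C=CCOC(=O)CC(=O)c1ccc(OCc2ccccc2)cc1OCOC
F3 | step 4 | 4-(3-methoxyphenyl) 1-(prop-2-en-1-yl) (3R)-2-[4-(benzyloxy)-2-(methoxymethoxy)benzoyl]-3-[bis(4-methoxyphenyl)methyl]butanedioate (C2 epimers) | COc1cccc(OC(=O)[C@@H](C(C(=O)OCC=C)C(=O)c2ccc(OCc3ccccc3)cc2OCOC)C(c2ccc(OC)cc2)c2ccc(OC)cc2)c1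
F4 | step 4 | 3-methoxyphenyl (2S)-4-[4-(benzyloxy)-2-(methoxymethoxy)phenyl]-2-[bis(4-methoxyphenyl)methyl]-4-oxobutanoate | COc1cccc(OC(=O)[C@@H](CC(=O)c2ccc(OCc3ccccc3)cc2OCOC)C(c2ccc(OC)cc2)c2ccc(OC)cc2)c1
F5 | step 5 | S-phenyl (2R)-2-[7-(benzyloxy)-4-oxo-4H-chromen-3-yl]-3,3-bis(4-methoxyphenyl)propanethioate | O=C(Sc1ccccc1)[C@@H](c1coc2cc(OCc3ccccc3)ccc2c1=O)C(c1ccc(OC)cc1)c1ccc(OC)cc1
F6 | step 5 | 7-(benzyloxy)-3-[(2R)-1-(2,4-dimethoxyphenyl)-3,3-bis(4-methoxyphenyl)-1-oxopropan-2-yl]-4H-chromen-4-one | COc1ccc(C(=O)[C@@H](c2coc3cc(OCc4ccccc4)ccc3c2=O)C(c2ccc(OC)cc2)c2ccc(OC)cc2)c(OC)c1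
F7 | step 6 | (2R)-2-[7-(benzyloxy)-4-oxo-4H-chromen-3-yl]-3,3-bis(4-methoxyphenyl)propanoic acid | OC(=O)[C@@H](c1coc2cc(OCc3ccccc3)ccc2c1=O)C(c1ccc(OC)cc1)c1ccc(OC)cc1
F8 | step 6 | (2R)-2-(7-hydroxy-4-oxo-4H-chromen-3-yl)-3,3-bis(4-hydroxyphenyl)propanoic acid | OC(=O)[C@@H](c1coc2cc(O)ccc2c1=O)C(c1ccc(O)cc1)c1ccc(O)cc1
F9 | step 6 | 3-methoxyphenyl (2R)-2-(7-hydroxy-4-oxo-4H-chromen-3-yl)-3,3-bis(4-hydroxyphenyl)propanoate | COc1cccc(OC(=O)[C@@H](c2coc3cc(O)ccc3c2=O)C(c2ccc(O)cc2)c2ccc(O)cc2)c1
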